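**Retrosynthetic overview**

1. The route rests on ring A: a phloroglucinol whose benzyl-bearing C8 lies between the oxygenated carbons C7 and C8a. This pattern arises when the ester α-carbon of a cinnamoyl-terminated 3,5,7-triketo ester already carries the benzyl group.
2. Ring C is opened at O1–C2: oxidative cyclisation of a 2'-hydroxychalcone whose only free hydroxyl is the benzyl-flanked one. The five methyl ethers are removed last.
3. Ring A is opened at C4a–C8a: Claisen cyclisation of triketo ester 11 to chalcone 13.
4. The chain of 11 is cut into methyl acetoacetate, 4-methoxybenzyl chloride, an acetyl Weinreb amide and a 3,4-dimethoxycinnamoyl Weinreb amide. These are joined by one enolate alkylation and two polyanion acylations.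
5. Ring order: ring A (step 5), then ring C (step 7). Ring B and the benzyl arene are brought in preformed.

Key step: step 5

Remark: polyketo esters 6 and 11 are drawn as keto forms although they exist as enol mixtures. Their C2 centre is racemic and disappears on aromatisation, and the target has no stereocentre. The two ring A hydroxyls are masked as methyl ethers because these survive hot I2/DMSO, where acetal protecting groups could be lost before ring C closes.

**Route**

Step 1
Reactants: 1 methyl acetoacetate (used in excess); 2 4-methoxybenzyl chloride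
Product: 3 methyl 2-(4-methoxybenzyl)-3-oxobutanoate (racemic)
Conditions: K2CO3, acetone, reflux
Reagents that add atoms: none
Why: Acetoacetic ester alkylation (SN2 of the stabilised enolate on a reactive benzylic chloride); excess 1 should limit dialkylation, and the new centre forms as a racemate that is later lost.

Step 2
Reactants: 3 methyl 2-(4-methoxybenzyl)-3-oxobutanoate; 4 N-methoxy-N-methylacetamide
Product: 6 methyl 2-(4-methoxybenzyl)-3,5-dioxohexanoate, via dilithium bis-enolate 5 (not isolated)
Conditions: LiN(i-Pr)2 (2.2 equiv), THF, 0 °C; then 4, −78 → 0 °C; cold aq. HCl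
Reagents that add atoms: none
Why: β-Keto ester dianion chemistry (Weiler-type): the second deprotonation occurs at the methyl group and this last-formed carbanion is the one acylated, while the Weinreb amide delivers a single acetyl group without over-addition.

Step 3
Reactants: 7 (E)-3,4-dimethoxycinnamic acid
Product: 9 (E)-3-(3,4-dimethoxyphenyl)-N-methoxy-N-methylprop-2-enamide, via acyl imidazolide 8 (not isolated)
Conditions: CDI, CH2Cl2, rt; then MeNHOMe·HCl, rt
Reagents that add atoms: N,O-dimethylhydroxylamine hydrochloride, CNOC.Cl
Why: Carboxylic acid activation as the acyl imidazolide followed by aminolysis (Weinreb amide formation); the E alkene is not touched.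

Step 4
Reactants: 6 methyl 2-(4-methoxybenzyl)-3,5-dioxohexanoate; 9 (E)-3-(3,4-dimethoxyphenyl)-N-methoxy-N-methylprop-2-enamide
Product: 11 methyl (E)-9-(3,4-dimethoxyphenyl)-2-(4-methoxybenzyl)-3,5,7-trioxonon-8-enoate, via trilithium tris-enolate 10 (not isolated)
Conditions: LiN(i-Pr)2 (3.3 equiv), THF, 0 °C; then 9, −78 → 0 °C; cold dilute HCl; used without long storage
Reagents that add atoms: none
Why: Polyanion C-acylation of a 3,5-diketo ester trianion at its terminal, least stabilised carbanion; the unsaturated Weinreb amide should react by 1,2-addition, not conjugate addition, and should stop at the ketone stage.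

Step 5
Reactants: 11 methyl (E)-9-(3,4-dimethoxyphenyl)-2-(4-methoxybenzyl)-3,5,7-trioxonon-8-enoate
Product: 13 (E)-3-(3,4-dimethoxyphenyl)-1-[2,4,6-trihydroxy-3-(4-methoxybenzyl)phenyl]prop-2-en-1-one, via acylcyclohexanetrione 12 (not isolated)
Conditions: Mg(OMe)2 (excess), MeOH, rt → reflux; then ice-cold 1 M HCl
Reagents that add atoms: none
Why: Excess Mg(OMe)2 turns 11 into a magnesium polyenolate in which the chelated 5,7-diketone unit is folded toward the ester, and C6 (between the C5 and C7 carbonyls) attacks the ester carbonyl C1; loss of methoxide gives trione 12, which enolises at once to the phloroglucinol, so the step is an intramolecular Claisen (Dieckmann-type) condensation followed by aromatisation, the reaction type known for 3,5,7-triketo esters going to acylphloroglucinols and the laboratory counterpart of the chalcone synthase ring closure. Ring A closes by 6-exo-trig attack of the enolate carbon on the ester carbonyl, forming the bond that becomes C4a–C8a of the flavone. No stereocentre is created, and the racemic C2 of 11 becomes an aromatic carbon. The selectivity needed is Claisen closure over aldol closure (C2 onto the C7 ketone) and over O-acylation to a 4-hydroxy-2-pyrone: the benzyl group on C2 makes the aldol adduct a quaternary β-hydroxy ketone that cannot become an arene and should revert by retro-aldol, and the pyrone is reopened by methoxide in methanol, whereas the Claisen product leaves the equilibrium as a chelated aromatic phenoxide. Because the ester carbonyl oxygen ends as the hydroxyl next to the benzyl-bearing carbon, the benzyl group is placed between two oxygenated carbons as the target requires. The chalcone should stay open while held as the magnesium phenoxide chelate; it is released with cold acid and used at once so that oxa-Michael closure to flavanones does not set in.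

Step 6
Reactants: 13 (E)-3-(3,4-dimethoxyphenyl)-1-[2,4,6-trihydroxy-3-(4-methoxybenzyl)phenyl]prop-2-en-1-one
Product: 14 (E)-3-(3,4-dimethoxyphenyl)-1-[2-hydroxy-4,6-dimethoxy-3-(4-methoxybenzyl)phenyl]prop-2-en-1-one
Conditions: Me2SO4 (2.1 equiv), K2CO3, acetone, 0 °C → rt
Reagents that add atoms: dimethyl sulfate, COS(=O)(=O)OC
Why: Williamson-type partial O-methylation: the para hydroxyl is unchelated and most acidic, and of the two ortho hydroxyls the one wedged between the benzyl group and the carbonyl is both more hindered and the stronger hydrogen-bond donor to C=O, so the second methyl should go to the open ortho hydroxyl and leave only the benzyl-flanked OH free.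

Step 7
Reactants: 14 (E)-3-(3,4-dimethoxyphenyl)-1-[2-hydroxy-4,6-dimethoxy-3-(4-methoxybenzyl)phenyl]prop-2-en-1-one
Product: 16 2-(3,4-dimethoxyphenyl)-5,7-dimethoxy-8-(4-methoxybenzyl)-4H-chromen-4-one, via flavanone 15 (not isolated)
Conditions: I2 (10 mol %), DMSO, 120 °C
Reagents that add atoms: none
Why: Iodine/DMSO oxidative cyclisation of a 2'-hydroxychalcone (6-endo oxa-Michael closure to flavanone 15, α-iodination and loss of HI, DMSO reoxidising HI to I2); the single free hydroxyl is the benzyl-flanked one, so O1 is bonded to the carbon next to the benzyl group and the 8-benzyl flavone should result.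

Step 8
Reactants: 16 2-(3,4-dimethoxyphenyl)-5,7-dimethoxy-8-(4-methoxybenzyl)-4H-chromen-4-one
Product: 17 8-(4-hydroxybenzyl)luteolin
Conditions: BBr3 (12 equiv), CH2Cl2, −78 °C → rt; then MeOH, H2O
Reagents that add atoms: none
Why: Lewis-acid cleavage of all five aryl methyl ethers by BBr3 (the 5-methoxy aided by chelation to the C4 carbonyl), run cold so that acid-induced opening and reclosure of ring C (Wessely–Moser isomerisation) and loss of the benzyl group are not expected.

**Compound list**

1 | methyl acetoacetate | COC(=O)CC(C)=O | starting material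
2 | 4-methoxybenzyl chloride | COc1ccc(CCl)cc1 | starting material
3 | methyl 2-(4-methoxybenzyl)-3-oxobutanoate (racemic) | COC(=O)C(Cc1ccc(OC)cc1)C(C)=O | intermediate
4 | N-methoxy-N-methylacetamide | CON(C)C(C)=O | starting material
5 | dilithium bis-enolate (dianion) of 3, not isolated | [Li+].[Li+].C=C([O-])C(Cc1ccc(OC)cc1)=C([O-])OC | intermediate
6 | methyl 2-(4-methoxybenzyl)-3,5-dioxohexanoate (racemic, enol mixture) | COC(=O)C(Cc1ccc(OC)cc1)C(=O)CC(C)=O | intermediate
7 | (E)-3,4-dimethoxycinnamic acid | COc1ccc(/C=C/C(=O)O)cc1OC | starting material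
8 | (E)-3-(3,4-dimethoxyphenyl)-1-(imidazol-1-yl)prop-2-en-1-one (acyl imidazolide), not isolated | COc1ccc(/C=C/C(=O)n2ccnc2)cc1OC | intermediate
9 | (E)-3-(3,4-dimethoxyphenyl)-N-methoxy-N-methylprop-2-enamide | COc1ccc(/C=C/C(=O)N(C)OC)cc1OC | intermediate
10 | trilithium tris-enolate (trianion) of 6, not isolated | [Li+].[Li+].[Li+].C=C([O-])C=C([O-])C(Cc1ccc(OC)cc1)=C([O-])OC | intermediate
11 | methyl (E)-9-(3,4-dimethoxyphenyl)-2-(4-methoxybenzyl)-3,5,7-trioxonon-8-enoate (racemic, enol mixture) | COC(=O)C(Cc1ccc(OC)cc1)C(=O)CC(=O)CC(=O)/C=C/c1ccc(OC)c(OC)c1 | intermediate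
12 | 2-(4-methoxybenzyl)-4-[(E)-3-(3,4-dimethoxyphenyl)prop-2-enoyl]cyclohexane-1,3,5-trione, not isolated | COc1ccc(CC2C(=O)CC(=O)C(C(=O)/C=C/c3ccc(OC)c(OC)c3)C2=O)cc1 | intermediate
13 | (E)-3-(3,4-dimethoxyphenyl)-1-[2,4,6-trihydroxy-3-(4-methoxybenzyl)phenyl]prop-2-en-1-one | COc1ccc(Cc2c(O)cc(O)c(C(=O)/C=C/c3ccc(OC)c(OC)c3)c2O)cc1 | intermediate
14 | (E)-3-(3,4-dimethoxyphenyl)-1-[2-hydroxy-4,6-dimethoxy-3-(4-methoxybenzyl)phenyl]prop-2-en-1-one | COc1ccc(Cc2c(OC)cc(OC)c(C(=O)/C=C/c3ccc(OC)c(OC)c3)c2O)cc1 | intermediate
15 | 2-(3,4-dimethoxyphenyl)-5,7-dimethoxy-8-(4-methoxybenzyl)chroman-4-one (racemic), not isolated | COc1ccc(Cc2c(OC)cc(OC)c3c2OC(c2ccc(OC)c(OC)c2)CC3=O)cc1 | intermediate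
16 | 2-(3,4-dimethoxyphenyl)-5,7-dimethoxy-8-(4-methoxybenzyl)-4H-chromen-4-one | COc1ccc(Cc2c(OC)cc(OC)c3c(=O)cc(-c4ccc(OC)c(OC)c4)oc23)cc1 | intermediate
17 | 8-(4-hydroxybenzyl)luteolin | O=c1cc(-c2ccc(O)c(O)c2)oc2c(Cc3ccc(O)cc3)c(O)cc(O)c12 | target

**Step count**

Total: 8 steps. Longest linear sequence: 7 steps (steps 1, 2, 4, 5, 6, 7, 8); step 3 is a side branch.

**Steps most likely to fail**

Step 5. The polyenolate may close in other modes (lactonisation to a 4-hydroxy-2-pyrone that is not reopened, or conjugate addition of C4 to the enone), or the free chalcone may isomerise to flavanones during work-up. The fallback takes ring A from a preformed phloroglucinol instead of building it; it sets out from compound 2 and returns at compound 14. Commercial 2,4,6-trihydroxyacetophenone is C-benzylated with 2 (aq. KOH, 0 °C → rt) to 1-[2,4,6-trihydroxy-3-(4-methoxybenzyl)phenyl]ethanone F1; only one mono-C-benzyl isomer is possible because the ring is symmetric. Partial methylation (Me2SO4, K2CO3, acetone) should give 1-[2-hydroxy-4,6-dimethoxy-3-(4-methoxybenzyl)phenyl]ethanone F2. Claisen–Schmidt condensation of this ketone with 3,4-dimethoxybenzaldehyde (KOH, EtOH, rt) should give chalcone 14.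

Step 4. The trianion may be quenched by proton transfer, may add in conjugate fashion, or the triketo ester may cyclise during acidic work-up. The fallback replaces the acylation by aldol addition and oxidation; it sets out from compound 6 and returns at compound 11. Trianion 10, made as in step 4, is added to commercial (E)-3,4-dimethoxycinnamaldehyde (THF, −78 °C) to give by 1,2-addition methyl (E)-9-(3,4-dimethoxyphenyl)-7-hydroxy-2-(4-methoxybenzyl)-3,5-dioxonon-8-enoate F3. Oxidation of its allylic alcohol with MnO2 (CH2Cl2, rt) should give 11.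

Step 6. Methylation may fall on the benzyl-flanked hydroxyl or go too far, or base-induced oxa-Michael closure to flavanones may outrun methylation. The fallback replaces selective protection by exhaustive protection and selective deprotection; it sets out from compound 13 and returns at compound 14. Exhaustive methylation (excess MeI, K2CO3, DMF, 40 °C; flavanones formed on the way should reopen and be methylated) gives (E)-3-(3,4-dimethoxyphenyl)-1-[2,4,6-trimethoxy-3-(4-methoxybenzyl)phenyl]prop-2-en-1-one F4. One equivalent of BCl3 (CH2Cl2, −78 → 0 °C) should then cleave, by carbonyl chelation, the ortho methoxy group that is forced out of the ring plane by its two neighbours, which is the benzyl-flanked one, giving 14.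

**Further compounds**

F1 | step 5 | 1-[2,4,6-trihydroxy-3-(4-methoxybenzyl)phenyl]ethanone | CC(=O)c1c(O)cc(O)c(Cc2ccc(OC)cc2)c1O
F2 | step 5 | 1-[2-hydroxy-4,6-dimethoxy-3-(4-methoxybenzyl)phenyl]ethanone | CC(=O)c1c(OC)cc(OC)c(Cc2ccc(OC)cc2)c1O
F3 | step 4 | methyl (E)-9-(3,4-dimethoxyphenyl)-7-hydroxy-2-(4-methoxybenzyl)-3,5-dioxonon-8-enoate (mixture of diastereomers) | COC(=O)C(Cc1ccc(OC)cc1)C(=O)CC(=O)CC(O)/C=C/c1ccc(OC)c(OC)c1
F4 | step 6 | (E)-3-(3,4-dimethoxyphenyl)-1-[2,4,6-trimethoxy-3-(4-methoxybenzyl)phenyl]prop-2-en-1-one | COc1ccc(Cc2c(OC)cc(OC)c(C(=O)/C=C/c3ccc(OC)c(OC)c3)c2OC)cc1
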